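Up to its second reading the violet run made product at 0.186 mM min⁻¹, and up to its last reading the red run made it at 0.180 mM min⁻¹, so the violet run began about as fast as the red one, though it held less solid substrate than the red run. Between the last two violet readings the rate was down to 0.0412 mM min⁻¹.

| flask | solid substrate | coupling partner | remark | time |
|---|---|---|---|---|
| red | 20 mM | 21 mM | the very flask that is asked about, followed so far |  |
| violet | 13 mM | 21 mM | run made earlier |  |
| flask | 20 mM | 21.0 mM |  | 1.5 h |

| run | time / min | product / % |
|---|---|---|
| red | 10.0 | 11.8 |
| red | 20.0 | 21.4 |
| red | 25.0 | 23.8 |
| red | 40.0 | 36.0 |
| violet | 12.0 | 17.9 |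
| violet | 30.0 | 43.0 |
| violet | 60.0 | 62.9 |
| violet | 90.0 | 72.4 |

(standard deviation of a reading: 1 percentage point)

- amount of product at 1.5 h, in percent of the solid substrate charged
- the change that raises the amount of product at 1.5 h, in percent of the solid substrate charged most ("none" if none brings more than 2 percentage points) (gamma / eta / theta / none)
- amount of product at 1.5 h, in percent of the solid substrate charged, after theta

- gamma: doubling the solubility of the solid substrate, all else as stated
- eta: doubling the dissolution coefficient of the solid substrate, all else as stated
- theta: doubling the amount of coupling partner, all else as stated

- solid substrate is a solid; its amount is given per volume of the solution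
- at the start none of the solid substrate is in solution

Solid substrate is the limiting reagent by charge, less of it being charged than of coupling partner, so its balance is written as open substrate, charge minus product; open partner is likewise charge minus product. Carrying the red line to 1.5 h gives 81.0%, but the bend in the violet run speaks against a straight line.

A better estimate uses the tail constant, the violet late rate divided by open substrate and open partner at mean product 8.79 mM: 8.02 × 10⁻⁴ mM⁻¹ min⁻¹, a reading with the scatter of two readings. The red rate then implies dissolved substrate held near 10.7 mM. By this reckoning the solid in the flask lasts about 51.7 min, open partner then stands at 11.7 mM, and the tail law carries on to 60.8%.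

But the line ignores falling partner. The same law with the whole charge dissolved from the start gives 61.1%. With doubled partner it gives 88.1%, a gain of 27 percentage points, more than the 0.30 points that dissolving the whole charge at once brings in this reckoning, so this reckoning chooses theta. One doubt stays: the readings show product alone, so open substrate may hold more than reacting substrate.

The forecast gives 62% (58% to 66%), theta, and 90% after it (84% to 95%), holding that “dissolution is fast compared with reaction”.

The flask gives 57.9%, and theta brings 75.7%.

    2 solid substrate → homo dimer (k = 0.0165 M⁻¹ s⁻¹)
    dissolved substrate + coupling partner → product (k = 0.0945 M⁻¹ s⁻¹)
    solid substrate ⇌ dissolved substrate, rate k3*(cs3 - [dissolved substrate]) while solid is left; crystals form when [dissolved substrate] > cs3 (solubility = 9.10 mM, k = 0.00198 s⁻¹)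
    coupling partner ⇌ dormant form (K = 2.40, k = 0.00181 s⁻¹)

At 1.50 h the open substrate of the flask, 42.1%, is 17.4% dissolved substrate and 24.7% homo dimer, each dimer counted as two. For the neighbour with 5.0 mM of solid substrate the tail law gives 74.0%; that neighbour reaches 92.2%, more than the law gives, with homo dimer at 1.70%. For the flask at 15.0 h the law gives 95.7%, while the flask reaches 75.3%. The flask is not at rest at 1.50 h: product still gains 17 points, about as much as the dissolved substrate then present, which falls to 0%. Coupling partner falls from 12.0% to 8.33% of its own charge, and homo dimer stands at 24.7%.

All runs were computed for an exercise; scatter was added.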